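**Plan**
- Retrosynthesis cuts, in order: the ester C–O bond; the C6–prenyl bond (dearomatising allylation); the C6–CH2 bond to the cyclobutane (Negishi coupling, fragment from (−)-verbenone); the lactone C–O bond; then the pyranone.
- The pyranone is a β-aryloxy ketone: C2–C3 is an aldol bond, and O1–C8a lies on the benzene ring ortho to the C4 ketone, where a fluoride can be displaced. Both bonds are cut together to give an ortho-fluoroaryl ethyl ketone and acetaldehyde.
- The ketone goes back by Friedel–Crafts acylation, phenyl conjugate addition, olefination and formylation to 1-fluoro-3,5-dimethoxybenzene. Every electrophile enters next to fluorine, so the carbon between the two oxygens is left for the last two C–C bonds.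
- Forward: side chain on the arene, pyranone ring (key step), lactone ring on demethylation, iodination and coupling, lactone opening with dearomatising prenylation, ester hydrolysis.
- Stereochemistry: benzylic centre from Rh/(R)-BINAP; C2 from the isopinocampheyl boron reagent and C3 by equilibration to trans; cyclobutane centres from (1S,5S)-verbenone; C6 from the palladium ligand.

Key step: step 5

Assumption: the face selectivities written for the reagent- or ligand-controlled steps 3, 5 and 13 follow the working models named in those steps; if a first run shows the opposite sense, the mirror-image ligand or boron reagent is used with nothing else changed.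

**Route**

Step 1
Reactants: 1 1-fluoro-3,5-dimethoxybenzene
Product: 2 2-fluoro-4,6-dimethoxybenzaldehyde
Conditions: POCl3, DMF, 0 → 60 °C; aq. NaOAc
Reagents that add atoms: N,N-dimethylformamide CN(C)C=O; water O
Why: Vilsmeier–Haack formylation should take the position para to one methoxy group and next to the small fluorine, because the site between the two methoxy groups is more hindered and has no para donor; no stereocentre is formed.

Step 2
Reactants: 2 2-fluoro-4,6-dimethoxybenzaldehyde; 3 trimethyl phosphonoacetate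
Product: 4 methyl (2E)-3-(2-fluoro-4,6-dimethoxyphenyl)prop-2-enoate
Conditions: NaH, THF, 0 °C → rt
Reagents that add atoms: none
Why: Horner–Wadsworth–Emmons olefination with a stabilised phosphonate anion should give the (E)-enoate.

Step 3
Reactants: 4 methyl (2E)-3-(2-fluoro-4,6-dimethoxyphenyl)prop-2-enoate; 5 phenylboronic acid
Product: 6 methyl (3S)-3-(2-fluoro-4,6-dimethoxyphenyl)-3-phenylpropanoate
Conditions: [Rh(OH)((R)-BINAP)]2 (1.5 mol %), 5 (2.5 equiv), 1,4-dioxane/H2O 10:1, 50 °C
Reagents that add atoms: none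
Why: Hayashi–Miyaura rhodium-catalysed asymmetric 1,4-addition, in which phenylrhodium inserts the enoate and water protonates the rhodium enolate, with the (R)-BINAP quadrant model for (E)-enoates expected to place phenyl on the face that makes the benzylic centre S.

Step 4
Reactants: 6 methyl (3S)-3-(2-fluoro-4,6-dimethoxyphenyl)-3-phenylpropanoate; 7 propanoyl chloride
Product: 8 methyl (3S)-3-(2-fluoro-4,6-dimethoxy-3-propanoylphenyl)-3-phenylpropanoate
Conditions: AlCl3, CH2Cl2, −20 → 0 °C
Reagents that add atoms: none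
Why: Friedel–Crafts acylation should go to the one free position that is para to a methoxy group and next to fluorine, the site between the two methoxy groups and the unactivated phenyl ring being slower, and the cold short reaction should spare the methyl ethers and the benzylic centre.

Step 5
Reactants: 8 methyl (3S)-3-(2-fluoro-4,6-dimethoxy-3-propanoylphenyl)-3-phenylpropanoate; 9 acetaldehyde
Product: 13 methyl (3S)-3-[(2R,3R)-5,7-dimethoxy-2,3-dimethyl-4-oxo-3,4-dihydro-2H-chromen-8-yl]-3-phenylpropanoate, via Z enol borinate 10 (not isolated), via syn aldol 11 (not isolated), via cis chromanone 12 (not isolated)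
Conditions: (−)-Ipc2BOTf [from (+)-α-pinene], i-Pr2NEt, CH2Cl2, −78 °C; 9, −78 → −20 °C; H2O2, MeOH, pH 7 buffer, 0 °C; then Cs2CO3, DMF, 0 °C → rt
Reagents that add atoms: none
Why: The boron triflate and Hünig's base should enolise the ethyl ketone, not the hindered ester, to Z enol borinate 10, which adds to acetaldehyde through a closed Zimmerman–Traxler chair and gives syn aldol 11 after peroxide work-up (diisopinocampheylboron aldol reaction of an ethyl ketone). The isopinocampheyl ligands are expected to direct attack to the Si face of the aldehyde, which sets the carbinol carbon R, and the Z enolate geometry sets the syn relationship. Caesium carbonate in DMF then makes the carbinol oxygen the nucleophile of an intramolecular nucleophilic aromatic substitution (addition–elimination through a Meisenheimer adduct) at the fluorine-bearing carbon; this closes the pyranone in a 6-exo mode, is activated by the ortho ketone, and is not slowed by the two methoxy groups because both are meta to that carbon. The carbinol C–O bond is not broken, so cis chromanone 12 keeps C2 as R, and the same mild base epimerises C3 through the enol to the diequatorial trans isomer 13, so C3 is set by thermodynamic control. The step needs one defined ring carbon for O1, which the single fluorine fixes, and ring closure faster than retro-aldol cleavage, for which the polar aprotic solvent, the caesium counter-ion and the low temperature are chosen.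

Step 6
Reactants: 13 methyl (3S)-3-[(2R,3R)-5,7-dimethoxy-2,3-dimethyl-4-oxo-3,4-dihydro-2H-chromen-8-yl]-3-phenylpropanoate
Product: 15 (2R,3R,10S)-5-hydroxy-2,3-dimethyl-10-phenyl-2,3,9,10-tetrahydro-4H,8H-pyrano[2,3-f]chromene-4,8-dione, via dihydroxy methyl ester 14 (not isolated)
Conditions: BBr3, CH2Cl2, −78 °C → rt; H2O; cat. TsOH, PhMe, 50 °C
Reagents that add atoms: none
Why: Lewis acid ether cleavage by boron tribromide should remove both methyl ethers while sparing the less basic ring oxygen of the chromanone, and the freed 7-hydroxyl then closes onto the neighbouring ester by acid-catalysed lactonisation, with no sp3 centre involved.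

Step 7
Reactants: 15 (2R,3R,10S)-5-hydroxy-2,3-dimethyl-10-phenyl-2,3,9,10-tetrahydro-4H,8H-pyrano[2,3-f]chromene-4,8-dione
Product: 16 (2R,3R,10S)-5-hydroxy-6-iodo-2,3-dimethyl-10-phenyl-2,3,9,10-tetrahydro-4H,8H-pyrano[2,3-f]chromene-4,8-dione
Conditions: NIS, MeCN, 0 °C → rt
Reagents that add atoms: N-iodosuccinimide O=C1CCC(=O)N1I
Why: Electrophilic aromatic iodination can only take C6, the last unsubstituted carbon of the phloroglucinol ring and ortho to the free phenol, since the phenyl ring is not activated.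

Step 8
Reactants: 17 (1S,5S)-(−)-verbenone
Product: 18 (1S,3R)-3-acetyl-2,2-dimethylcyclobutane-1-carboxylic acid
Conditions: RuCl3·xH2O (cat.), NaIO4, CCl4/MeCN/H2O, rt
Reagents that add atoms: sodium periodate [Na+].[O-]I(=O)(=O)=O; water O
Why: Ruthenium tetroxide cleavage of the enone C=C bond followed by oxidative loss of CO2 from the α-keto acid should leave the cis-1,3-disubstituted cyclobutane with both stereocentres of verbenone intact.

Step 9
Reactants: 18 (1S,3R)-3-acetyl-2,2-dimethylcyclobutane-1-carboxylic acid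
Product: 19 (1S,3S)-2,2-dimethyl-3-(prop-1-en-2-yl)cyclobutane-1-carboxylic acid
Conditions: KHMDS (1 equiv), THF, −78 °C; Ph3P=CH2 (from Ph3PCH3Br, KHMDS), −78 → 0 °C; aq. citric acid
Reagents that add atoms: methyltriphenylphosphonium bromide C[P+](c1ccccc1)(c1ccccc1)c1ccccc1.[Br-]
Why: Wittig methylenation of the methyl ketone on the pre-formed carboxylate salt with a ylide free of excess base at low temperature should not epimerise the α-carbon, so the cis relationship is kept.

Step 10
Reactants: 19 (1S,3S)-2,2-dimethyl-3-(prop-1-en-2-yl)cyclobutane-1-carboxylic acid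
Product: 20 [(1S,3S)-2,2-dimethyl-3-(prop-1-en-2-yl)cyclobutyl]methanol
Conditions: LiAlH4, Et2O, 0 °C → rt
Reagents that add atoms: none
Why: Hydride reduction of the carboxylic acid to the primary alcohol leaves the 1,1-disubstituted alkene and both stereocentres untouched.

Step 11
Reactants: 20 [(1S,3S)-2,2-dimethyl-3-(prop-1-en-2-yl)cyclobutyl]methanol
Product: 21 (1S,3S)-1-(iodomethyl)-2,2-dimethyl-3-(prop-1-en-2-yl)cyclobutane
Conditions: I2, PPh3, imidazole, CH2Cl2, 0 °C → rt
Reagents that add atoms: iodine II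
Why: Appel iodination proceeds by SN2 at the primary carbon under buffered, non-acidic conditions that the acid-sensitive isopropenylcyclobutane should tolerate.

Step 12
Reactants: 16 (2R,3R,10S)-5-hydroxy-6-iodo-2,3-dimethyl-10-phenyl-2,3,9,10-tetrahydro-4H,8H-pyrano[2,3-f]chromene-4,8-dione; 21 (1S,3S)-1-(iodomethyl)-2,2-dimethyl-3-(prop-1-en-2-yl)cyclobutane
Product: 23 (2R,3R,10S)-6-{[(1R,3S)-2,2-dimethyl-3-(prop-1-en-2-yl)cyclobutyl]methyl}-5-hydroxy-2,3-dimethyl-10-phenyl-2,3,9,10-tetrahydro-4H,8H-pyrano[2,3-f]chromene-4,8-dione, via alkylzinc iodide 22 (not isolated)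
Conditions: 21, Zn dust, LiCl, THF, 40 °C; then 16, Pd(OAc)2, SPhos, THF, rt → 40 °C (zinc reagent in excess)
Reagents that add atoms: none
Why: Negishi cross-coupling, in which zinc insertion gives alkylzinc 22 that transmetalates to the arylpalladium iodide, should form the C6–CH2 bond because reductive elimination from the SPhos complex outruns β-hydride elimination and protonation by the chelated phenol, and no stereocentre sits at the reacting carbons.

Step 13
Reactants: 23 (2R,3R,10S)-6-{[(1R,3S)-2,2-dimethyl-3-(prop-1-en-2-yl)cyclobutyl]methyl}-5-hydroxy-2,3-dimethyl-10-phenyl-2,3,9,10-tetrahydro-4H,8H-pyrano[2,3-f]chromene-4,8-dione; 24 3-methylbut-2-en-1-yl acetate (prenyl acetate)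
Product: 26 methyl (3S)-3-[(2R,3R,6R)-6-{[(1R,3S)-2,2-dimethyl-3-(prop-1-en-2-yl)cyclobutyl]methyl}-5-hydroxy-2,3-dimethyl-6-(3-methylbut-2-en-1-yl)-4,7-dioxo-3,4,6,7-tetrahydro-2H-chromen-8-yl]-3-phenylpropanoate, via ring-opened methyl ester 25 (not isolated)
Conditions: NaOMe (2.1 equiv), THF/MeOH, 0 °C, evaporate; Pd2(dba)3·CHCl3, (R,R)-DACH-phenyl Trost ligand, 24, THF, 0 °C → rt; aq. NaH2PO4
Reagents that add atoms: sodium methoxide C[O-].[Na+]
Why: Proposed new method: methoxide opens the aryl lactone to methyl ester 25 as its bis-phenoxide, a soft nucleophile of the 2-alkyl-1,3-dicarbonyl type whose C6 should attack the unsubstituted terminus of the prenyl–palladium complex from outside (Tsuji–Trost allylic alkylation with dearomatisation), C-alkylation being the irreversible sink while O-prenylation reverses under palladium, and the chiral ligand pocket rather than the remote substrate stereocentres is expected to choose the face that makes C6 R; the closest known reactions are the palladium-catalysed asymmetric allylic alkylation of prochiral β-dicarbonyl and 2-naphthol nucleophiles and the non-asymmetric dearomatising allylation of acylphloroglucinols.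

Step 14
Reactants: 26 methyl (3S)-3-[(2R,3R,6R)-6-{[(1R,3S)-2,2-dimethyl-3-(prop-1-en-2-yl)cyclobutyl]methyl}-5-hydroxy-2,3-dimethyl-6-(3-methylbut-2-en-1-yl)-4,7-dioxo-3,4,6,7-tetrahydro-2H-chromen-8-yl]-3-phenylpropanoate
Product: 27 (3S)-3-[(2R,3R,6R)-6-{[(1R,3S)-2,2-dimethyl-3-(prop-1-en-2-yl)cyclobutyl]methyl}-5-hydroxy-2,3-dimethyl-6-(3-methylbut-2-en-1-yl)-4,7-dioxo-3,4,6,7-tetrahydro-2H-chromen-8-yl]-3-phenylpropanoic acid (CNP0103716.3)
Conditions: LiOH, THF/MeOH/H2O, 0 °C → rt; 1 M HCl
Reagents that add atoms: lithium hydroxide [Li+].[OH-]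
Why: Saponification of the methyl ester should leave all stereocentres alone, because in base the vinylogous acid is a delocalised anion that disfavours β-elimination of the pyranone oxygen and the C6 quaternary centre has no enolisable hydrogen.

**Compound list**

1 | 1-fluoro-3,5-dimethoxybenzene | COc1cc(F)cc(OC)c1 | starting material
2 | 2-fluoro-4,6-dimethoxybenzaldehyde | COc1cc(F)c(C=O)c(OC)c1 | intermediate
3 | trimethyl phosphonoacetate | COC(=O)CP(=O)(OC)OC | starting material
4 | methyl (2E)-3-(2-fluoro-4,6-dimethoxyphenyl)prop-2-enoate | COC(=O)/C=C/c1c(F)cc(OC)cc1OC | intermediate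
5 | phenylboronic acid | OB(O)c1ccccc1 | starting material
6 | methyl (3S)-3-(2-fluoro-4,6-dimethoxyphenyl)-3-phenylpropanoate | COC(=O)C[C@@H](c1ccccc1)c1c(F)cc(OC)cc1OC | intermediate
7 | propanoyl chloride | CCC(=O)Cl | starting material
8 | methyl (3S)-3-(2-fluoro-4,6-dimethoxy-3-propanoylphenyl)-3-phenylpropanoate | COC(=O)C[C@@H](c1ccccc1)c1c(F)c(C(=O)CC)c(OC)cc1OC | intermediate
9 | acetaldehyde | CC=O | starting material
10 | (Z)-enol bis[(1R,2S,3R,5R)-isopinocampheyl]borinate of ketone 8 | C/C=C(\OB([C@@H]1C[C@@H]2C[C@H]([C@H]1C)C2(C)C)[C@@H]1C[C@@H]2C[C@H]([C@H]1C)C2(C)C)c1c(OC)cc(OC)c([C@@H](CC(=O)OC)c2ccccc2)c1F | intermediate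
11 | methyl (3S)-3-{2-fluoro-3-[(2S,3R)-3-hydroxy-2-methylbutanoyl]-4,6-dimethoxyphenyl}-3-phenylpropanoate | COC(=O)C[C@@H](c1ccccc1)c1c(F)c(C(=O)[C@@H](C)[C@@H](C)O)c(OC)cc1OC | intermediate
12 | methyl (3S)-3-[(2R,3S)-5,7-dimethoxy-2,3-dimethyl-4-oxo-3,4-dihydro-2H-chromen-8-yl]-3-phenylpropanoate | COC(=O)C[C@@H](c1ccccc1)c1c2O[C@H](C)[C@H](C)C(=O)c2c(OC)cc1OC | intermediate
13 | methyl (3S)-3-[(2R,3R)-5,7-dimethoxy-2,3-dimethyl-4-oxo-3,4-dihydro-2H-chromen-8-yl]-3-phenylpropanoate | COC(=O)C[C@@H](c1ccccc1)c1c2O[C@H](C)[C@@H](C)C(=O)c2c(OC)cc1OC | intermediate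
14 | methyl (3S)-3-[(2R,3R)-5,7-dihydroxy-2,3-dimethyl-4-oxo-3,4-dihydro-2H-chromen-8-yl]-3-phenylpropanoate | COC(=O)C[C@@H](c1ccccc1)c1c2O[C@H](C)[C@@H](C)C(=O)c2c(O)cc1O | intermediate
15 | (2R,3R,10S)-5-hydroxy-2,3-dimethyl-10-phenyl-2,3,9,10-tetrahydro-4H,8H-pyrano[2,3-f]chromene-4,8-dione | O=C1C[C@@H](c2ccccc2)c2c3O[C@H](C)[C@@H](C)C(=O)c3c(O)cc2O1 | intermediate
16 | (2R,3R,10S)-5-hydroxy-6-iodo-2,3-dimethyl-10-phenyl-2,3,9,10-tetrahydro-4H,8H-pyrano[2,3-f]chromene-4,8-dione | O=C1C[C@@H](c2ccccc2)c2c3O[C@H](C)[C@@H](C)C(=O)c3c(O)c(I)c2O1 | intermediate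
17 | (1S,5S)-(−)-verbenone | CC1=CC(=O)[C@H]2C[C@@H]1C2(C)C | starting material
18 | (1S,3R)-3-acetyl-2,2-dimethylcyclobutane-1-carboxylic acid | CC(=O)[C@@H]1C[C@H](C(=O)O)C1(C)C | intermediate
19 | (1S,3S)-2,2-dimethyl-3-(prop-1-en-2-yl)cyclobutane-1-carboxylic acid | C=C(C)[C@@H]1C[C@H](C(=O)O)C1(C)C | intermediate
20 | [(1S,3S)-2,2-dimethyl-3-(prop-1-en-2-yl)cyclobutyl]methanol | C=C(C)[C@@H]1C[C@H](CO)C1(C)C | intermediate
21 | (1S,3S)-1-(iodomethyl)-2,2-dimethyl-3-(prop-1-en-2-yl)cyclobutane | C=C(C)[C@@H]1C[C@H](CI)C1(C)C | intermediate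
22 | {[(1S,3S)-2,2-dimethyl-3-(prop-1-en-2-yl)cyclobutyl]methyl}zinc iodide | C=C(C)[C@@H]1C[C@H](C[Zn]I)C1(C)C | intermediate
23 | (2R,3R,10S)-6-{[(1R,3S)-2,2-dimethyl-3-(prop-1-en-2-yl)cyclobutyl]methyl}-5-hydroxy-2,3-dimethyl-10-phenyl-2,3,9,10-tetrahydro-4H,8H-pyrano[2,3-f]chromene-4,8-dione | O=C1C[C@@H](c2ccccc2)c2c3O[C@H](C)[C@@H](C)C(=O)c3c(O)c(C[C@H]3C[C@@H](C(C)=C)C3(C)C)c2O1 | intermediate
24 | 3-methylbut-2-en-1-yl acetate | CC(C)=CCOC(C)=O | starting material
25 | methyl (3S)-3-[(2R,3R)-6-{[(1R,3S)-2,2-dimethyl-3-(prop-1-en-2-yl)cyclobutyl]methyl}-5,7-dihydroxy-2,3-dimethyl-4-oxo-3,4-dihydro-2H-chromen-8-yl]-3-phenylpropanoate | COC(=O)C[C@@H](c1ccccc1)c1c2O[C@H](C)[C@@H](C)C(=O)c2c(O)c(C[C@H]2C[C@@H](C(C)=C)C2(C)C)c1O | intermediate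
26 | methyl (3S)-3-[(2R,3R,6R)-6-{[(1R,3S)-2,2-dimethyl-3-(prop-1-en-2-yl)cyclobutyl]methyl}-5-hydroxy-2,3-dimethyl-6-(3-methylbut-2-en-1-yl)-4,7-dioxo-3,4,6,7-tetrahydro-2H-chromen-8-yl]-3-phenylpropanoate | C=C(C)[C@@H]1C[C@H](C[C@@]2(CC=C(C)C)C(=O)C([C@@H](CC(=O)OC)c3ccccc3)=C3O[C@H](C)[C@@H](C)C(=O)C3=C2O)C1(C)C | intermediate
27 | (3S)-3-[(2R,3R,6R)-6-{[(1R,3S)-2,2-dimethyl-3-(prop-1-en-2-yl)cyclobutyl]methyl}-5-hydroxy-2,3-dimethyl-6-(3-methylbut-2-en-1-yl)-4,7-dioxo-3,4,6,7-tetrahydro-2H-chromen-8-yl]-3-phenylpropanoic acid | C=C(C)[C@@H]1C[C@H](C[C@@]2(CC=C(C)C)C(=O)C([C@@H](CC(=O)O)c3ccccc3)=C3O[C@H](C)[C@@H](C)C(=O)C3=C2O)C1(C)C | target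

**Step count and risks**

Total steps: 14. Longest linear sequence: 10 steps (steps 1–7 and 12–14, from 1-fluoro-3,5-dimethoxybenzene); the cyclobutane fragment takes 4 steps (8–11).

Step 13 (proposed new method). What may go wrong: the ligand may not tell apart the two faces of the flat bis-phenoxide, or prenyl may be delivered to oxygen, to C8, or through its substituted terminus. Fallback with known chemistry: setting out from lactone 23, aqueous KOH opens the lactone to the carboxylate bis-phenoxide, and prenyl bromide at 0 °C alkylates C6 without a catalyst (alkylative dearomatisation of an acylphloroglucinol in water). Acidification gives acid 27 directly, together with its C6 epimer, (3S)-3-[(2R,3R,6S)-6-{[(1R,3S)-2,2-dimethyl-3-(prop-1-en-2-yl)cyclobutyl]methyl}-5-hydroxy-2,3-dimethyl-6-(3-methylbut-2-en-1-yl)-4,7-dioxo-3,4,6,7-tetrahydro-2H-chromen-8-yl]-3-phenylpropanoic acid F1. The two are separated by preparative HPLC; the route is rejoined at 27 and step 14 is not needed.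

Step 5. What may go wrong: retro-aldol cleavage of the caesium aldolate before ring closure, which would scramble C2 and C3, or incomplete face selectivity of the boron enolate towards the small aldehyde. Fallback, which closes the ring without an alkoxide: setting out from ketone 8, fluoride is exchanged for hydroxide with acetohydroxamic acid and K2CO3 in DMSO to give methyl (3S)-3-(2-hydroxy-4,6-dimethoxy-3-propanoylphenyl)-3-phenylpropanoate F2. TBSOTf and 2,6-lutidine give methyl (3S)-3-{2-[(tert-butyldimethylsilyl)oxy]-4,6-dimethoxy-3-propanoylphenyl}-3-phenylpropanoate F3. The boron aldol with the mirror-image reagent (+)-Ipc2BOTf and acetaldehyde gives methyl (3S)-3-{2-[(tert-butyldimethylsilyl)oxy]-3-[(2R,3S)-3-hydroxy-2-methylbutanoyl]-4,6-dimethoxyphenyl}-3-phenylpropanoate F4, and TBAF buffered with acetic acid frees methyl (3S)-3-{2-hydroxy-3-[(2R,3S)-3-hydroxy-2-methylbutanoyl]-4,6-dimethoxyphenyl}-3-phenylpropanoate F5. Mitsunobu etherification (PPh3, DIAD, THF, 0 °C) then closes the pyranone under neutral conditions with inversion at the carbinol carbon, which turns the syn aldol into the trans-(2R,3R) chromanone; the route is rejoined at 13.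

Step 3. What may go wrong: slow insertion of the hindered, electron-rich β-aryl enoate into phenylrhodium, so that protodeboronation of the boronic acid wins, or an insufficient preference between the enoate faces. Fallback with an auxiliary in place of the catalyst: setting out from aldehyde 2, Horner–Wadsworth–Emmons olefination with diethyl {2-oxo-2-[(4R)-2-oxo-4-phenyl-1,3-oxazolidin-3-yl]ethyl}phosphonate (LiCl, i-Pr2NEt, MeCN) gives (4R)-3-[(2E)-3-(2-fluoro-4,6-dimethoxyphenyl)prop-2-enoyl]-4-phenyl-1,3-oxazolidin-2-one F6. PhMgBr with CuBr·SMe2 in THF at −40 °C adds to the chelated s-cis imide anti to the auxiliary phenyl group and should give (4R)-3-[(3S)-3-(2-fluoro-4,6-dimethoxyphenyl)-3-phenylpropanoyl]-4-phenyl-1,3-oxazolidin-2-one F7. NaOMe in MeOH at 0 °C releases the auxiliary and rejoins the route at ester 6.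

Further compounds
F1 | step 13 | (3S)-3-[(2R,3R,6S)-6-{[(1R,3S)-2,2-dimethyl-3-(prop-1-en-2-yl)cyclobutyl]methyl}-5-hydroxy-2,3-dimethyl-6-(3-methylbut-2-en-1-yl)-4,7-dioxo-3,4,6,7-tetrahydro-2H-chromen-8-yl]-3-phenylpropanoic acid | C=C(C)[C@@H]1C[C@H](C[C@]2(CC=C(C)C)C(=O)C([C@@H](CC(=O)O)c3ccccc3)=C3O[C@H](C)[C@@H](C)C(=O)C3=C2O)C1(C)C
F2 | step 5 | methyl (3S)-3-(2-hydroxy-4,6-dimethoxy-3-propanoylphenyl)-3-phenylpropanoate | COC(=O)C[C@@H](c1ccccc1)c1c(O)c(C(=O)CC)c(OC)cc1OC
F3 | step 5 | methyl (3S)-3-{2-[(tert-butyldimethylsilyl)oxy]-4,6-dimethoxy-3-propanoylphenyl}-3-phenylpropanoate | COC(=O)C[C@@H](c1ccccc1)c1c(O[Si](C)(C)C(C)(C)C)c(C(=O)CC)c(OC)cc1OC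
F4 | step 5 | methyl (3S)-3-{2-[(tert-butyldimethylsilyl)oxy]-3-[(2R,3S)-3-hydroxy-2-methylbutanoyl]-4,6-dimethoxyphenyl}-3-phenylpropanoate | COC(=O)C[C@@H](c1ccccc1)c1c(O[Si](C)(C)C(C)(C)C)c(C(=O)[C@H](C)[C@H](C)O)c(OC)cc1OC
F5 | step 5 | methyl (3S)-3-{2-hydroxy-3-[(2R,3S)-3-hydroxy-2-methylbutanoyl]-4,6-dimethoxyphenyl}-3-phenylpropanoate | COC(=O)C[C@@H](c1ccccc1)c1c(O)c(C(=O)[C@H](C)[C@H](C)O)c(OC)cc1OC
F6 | step 3 | (4R)-3-[(2E)-3-(2-fluoro-4,6-dimethoxyphenyl)prop-2-enoyl]-4-phenyl-1,3-oxazolidin-2-one | O=C(/C=C/c1c(F)cc(OC)cc1OC)N1C(=O)OC[C@H]1c1ccccc1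
F7 | step 3 | (4R)-3-[(3S)-3-(2-fluoro-4,6-dimethoxyphenyl)-3-phenylpropanoyl]-4-phenyl-1,3-oxazolidin-2-one | O=C(C[C@@H](c1ccccc1)c1c(F)cc(OC)cc1OC)N1C(=O)OC[C@H]1c1ccccc1
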